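**Retrosynthetic overview**

1. Quinone ring locants: C1(=O), C2 (side chain), C3 (CH3), C4(=O), C5 and C6 (CH3). The last C–C bond made is C2–C3, closed by a ring-forming anodic coupling of the two silyl enol ethers of an open-chain (Z)-enedione; the same electrolysis carries the new ring on to the quinone.
2. Enabling feature: in the six-membered ring, C2 and C3 are each the α-carbon of a ring carbonyl (C1, C4), so C2–C3 is the central bond of a 1,4-dicarbonyl (enol-plus-enol union), and the tetrasubstituted C5=C6 alkene opposite holds both termini cis.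
3. (Z)-Enedione ⇐ tetrasubstituted furan (temporary ring that fixes the C5=C6 geometry, then opened oxidatively) ⇐ (Z)-iodoalkenyl carbinol (2-butyne + propanal on titanium) + C22 δ-hydroxy Weinreb amide.
4. C22 amide ⇐ natural phytol: C7' and C11' are bought, C3' is set by Sharpless epoxidation and relayed through Red-Al opening, and oxidation/Wittig adds the two carbons that become C1 and C2.
5. Ring order: furan (step 6, temporary) → opened (step 7) → quinone carbocycle, the only ring of the target (step 9).

Key step: step 9

Assumption: natural (2E,7R,11R)-phytol is bought as a single stereoisomer; the racemic carbinol centre of 12 and the enol ether geometries of 17 are left undefined because both are destroyed on the way to the quinone.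

**Route**

Step 1
Reactants: 1 (2E,7R,11R)-phytol
Product: 2 (2R,3R)-2,3-epoxyphytol
Conditions: Ti(OiPr)4 (10 mol%), D-(−)-diethyl tartrate (12 mol%), t-BuOOH (2 equiv, decane), 4 Å MS, CH2Cl2, −20 °C
Reagents that add atoms: tert-butyl hydroperoxide, CC(C)(C)OO
Why: Katsuki–Sharpless asymmetric epoxidation of an (E)-trisubstituted allylic alcohol, a reliable substrate class, in which the titanium/D-(−)-tartrate catalyst should deliver oxygen to the face that gives the (2R,3R)-epoxide and so sets the future C3' carbinol as R under catalyst control while the remote C7 and C11 centres are untouched.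

Step 2
Reactants: 2 (2R,3R)-2,3-epoxyphytol
Product: 3 (3R,7R,11R)-3,7,11,15-tetramethylhexadecane-1,3-diol
Conditions: NaAlH2(OCH2CH2OCH3)2 (Red-Al, 2 equiv), THF, 0 → 23 °C; aq. Rochelle salt
Reagents that add atoms: none
Why: Regioselective reductive opening of a 2,3-epoxy alcohol by Red-Al, in which the aluminium alkoxide delivers hydride intramolecularly to C2 (also the less substituted epoxide carbon) to give the 1,3-diol, and since the C3–O bond is not broken the tertiary carbinol keeps its R configuration.

Step 3
Reactants: 3 (3R,7R,11R)-3,7,11,15-tetramethylhexadecane-1,3-diol; 4 N-methoxy-N-methyl-2-(triphenyl-λ5-phosphanylidene)acetamide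
Product: 6 (2E,5R,9R,13R)-5-hydroxy-N-methoxy-N,5,9,13,17-pentamethyloctadec-2-enamide, via hydroxy aldehyde 5 (not isolated)
Conditions: PhI(OAc)2 (1.1 equiv), TEMPO (10 mol%), CH2Cl2, 23 °C; then 4 (1.3 equiv), 23 → 40 °C
Reagents that add atoms: none
Why: Nitroxyl-catalysed oxidation touches only the primary alcohol (the tertiary one cannot be oxidised), and Wittig olefination in the same flask with a stabilised, non-basic amide ylide should trap the retro-aldol-prone β-hydroxy aldehyde as the (E)-enamide, adding the two carbons that become C1 and C2 of the quinone.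

Step 4
Reactants: 6 (2E,5R,9R,13R)-5-hydroxy-N-methoxy-N,5,9,13,17-pentamethyloctadec-2-enamide
Product: 7 (5R,9R,13R)-5-hydroxy-N-methoxy-N,5,9,13,17-pentamethyloctadecanamide
Conditions: H2 (1 atm), 10% Pd/C, EtOAc, 23 °C
Reagents that add atoms: none
Why: Heterogeneous catalytic hydrogenation of a disubstituted conjugated alkene, under which the amide N–O bond, the homoallylic tertiary alcohol and the stereocentres should be unaffected.

Step 5
Reactants: 8 but-2-yne; 9 propanal
Product: 12 (Z)-5-iodo-4-methylhex-4-en-3-ol, via alkyne–titanium complex 10 (not isolated), via oxatitanacyclopentene 11 (not isolated)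
Conditions: Ti(OiPr)4 (1.0 equiv), i-PrMgCl (2.0 equiv), Et2O, −78 → −50 °C; then 9, −78 °C; then I2, −78 → 0 °C
Reagents that add atoms: iodine, II
Why: Reductive alkyne–aldehyde coupling on low-valent titanium, in which the divalent titanium–alkyne complex 10 inserts propanal to give oxatitanacycle 11 with metal and carbinol carbon held cis by the ring, so that iodinolysis of the Ti–C(sp2) bond with retention should give the (Z)-iodide (the alkyne is symmetrical, so there is no regiochemical question).

Step 6
Reactants: 12 (Z)-5-iodo-4-methylhex-4-en-3-ol; 7 (5R,9R,13R)-5-hydroxy-N-methoxy-N,5,9,13,17-pentamethyloctadecanamide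
Product: 15 (4R,8R,12R)-1-(5-ethyl-3,4-dimethylfuran-2-yl)-4,8,12,16-tetramethylheptadecan-4-ol, via alkenyllithium alkoxide 13 (not isolated), via hydroxy enone 14 (not isolated)
Conditions: 12 (2.3 equiv), t-BuLi (3.0 equiv per 12), Et2O, −78 °C; then 7, THF, −78 → 0 °C; aq. NH4Cl; then PPTS (cat.), CH2Cl2, 23 °C
Reagents that add atoms: none
Why: Iodine–lithium exchange with retention of alkene geometry and acylation of the alkenyllithium by the Weinreb amide (stable chelated tetrahedral intermediate, no over-addition, one equivalent of 13 being spent on the tertiary hydroxyl) should give the (Z)-γ-hydroxy enone 14, which cyclodehydrates under mild acid to the aromatic furan, a temporary ring that locks the later C5=C6 alkene as cis.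

Step 7
Reactants: 15 (4R,8R,12R)-1-(5-ethyl-3,4-dimethylfuran-2-yl)-4,8,12,16-tetramethylheptadecan-4-ol
Product: 16 (4Z,10R,14R,18R)-10-hydroxy-4,5,10,14,18,22-hexamethyltricos-4-ene-3,6-dione
Conditions: mCPBA (1.05 equiv), NaHCO3, CH2Cl2, 0 °C, dark
Reagents that add atoms: 3-chloroperoxybenzoic acid (mCPBA), OOC(=O)c1cccc(Cl)c1
Why: Peracid oxidative ring opening of a tetraalkylfuran to the cis-2-ene-1,4-dione is a standard unmasking, the alkene is necessarily Z because it was a ring bond of the furan, and the saturated chain and tertiary alcohol should be inert.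

Step 8
Reactants: 16 (4Z,10R,14R,18R)-10-hydroxy-4,5,10,14,18,22-hexamethyltricos-4-ene-3,6-dione
Product: 17 (4Z,10R,14R,18R)-4,5,10,14,18,22-hexamethyl-3,6,10-tris(triethylsilyloxy)tricosa-2,4,6-triene
Conditions: Et3SiOTf (3.6 equiv), Et3N (6 equiv), CH2Cl2, −78 → 0 °C; pentane, filtration; used at once
Reagents that add atoms: triethylsilyl trifluoromethanesulfonate, CC[Si](CC)(CC)OS(=O)(=O)C(F)(F)F
Why: Soft enolisation by silyl triflate and amine, which gives 2-silyloxydienes from enones without a free enolate (so no intramolecular aldol), should remove the α'-protons next to each O-silylated carbonyl because the crowded cis-diacyl alkene is twisted out of conjugation and the vinylic methyl protons are therefore not activated, and the triflate also silylates the tertiary alcohol, masking it for the anodic step.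

Step 9
Reactants: 17 (4Z,10R,14R,18R)-4,5,10,14,18,22-hexamethyl-3,6,10-tris(triethylsilyloxy)tricosa-2,4,6-triene
Product: 21 α-tocopherylquinone, via dihydroquinone silyl ether 18 (not isolated), via hydroquinone silyl ether 19 (not isolated), via quinone silyl ether 20 (not isolated)
Conditions: reticulated vitreous carbon anode, Pt cathode, divided cell, constant current (4.2 F/mol), LiClO4 (0.1 M), 2,6-lutidine (6 equiv), MeOH/CH2Cl2 1:4, 0 °C; then 1 M HCl, THF, 23 °C
Reagents that add atoms: none
Why: Proposed new method: anodic one-electron oxidation of one silyl enol ether gives a radical cation whose α-carbon is attacked by the nucleophilic α-carbon of the second enol ether, forming the C2–C3 bond; loss of the silyl group to methanol, a second electron transfer and a second desilylation give dihydroquinone 18, which enolises to hydroquinone 19 and, being easier to oxidise than 17, is taken on at the same electrode by two further electrons to quinone 20, after which dilute acid cleaves the tertiary silyl ether. The closest known reaction types are the oxidative (anodic or metal-mediated) coupling of silyl enol ethers and enolates to 1,4-diketones and the intramolecular anodic coupling of enol ethers with electron-rich alkenes, here applied to the bis(enol ether) of a (Z)-enedione and run through to the quinone oxidation level. The six-membered carbocycle closes by a 6-endo-trig radical-cation/enol ether coupling, which is equally a hole-catalysed 6π-electrocyclisation of the (Z)-hexatriene, and a purely thermal disrotatory closure before electron transfer would converge on the same quinone because the resulting bis(silyloxy)cyclohexadiene is oxidised more easily still. No stereocentre is created in the product: the two sp3 carbons formed in 18 become sp2 on aromatisation, and the three side-chain centres are remote, saturated and untouched. The selectivity needed is ring-closing C–C coupling rather than capture of the radical cation by methanol, and survival of the quinone; the first is secured by the Z-configured C5=C6 alkene, which holds the two enol termini within bonding distance, and by the low methanol content, the second by the divided cell and by the fully substituted quinone ring, which offers no site for nucleophilic addition.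

**Compound list**

1 | (2E,7R,11R)-3,7,11,15-tetramethylhexadec-2-en-1-ol (natural phytol) | OC/C=C(\C)CCC[C@H](C)CCC[C@H](C)CCCC(C)C | starting material
2 | [(2R,3R)-3-methyl-3-[(4R,8R)-4,8,12-trimethyltridecyl]oxiran-2-yl]methanol | OC[C@H]1O[C@]1(C)CCC[C@H](C)CCC[C@H](C)CCCC(C)C | intermediate
3 | (3R,7R,11R)-3,7,11,15-tetramethylhexadecane-1,3-diol | OCC[C@](C)(O)CCC[C@H](C)CCC[C@H](C)CCCC(C)C | intermediate
4 | N-methoxy-N-methyl-2-(triphenyl-λ5-phosphanylidene)acetamide | CON(C)C(=O)C=P(c1ccccc1)(c1ccccc1)c1ccccc1 | starting material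
5 | (3R,7R,11R)-3-hydroxy-3,7,11,15-tetramethylhexadecanal | O=CC[C@](C)(O)CCC[C@H](C)CCC[C@H](C)CCCC(C)C | intermediate
6 | (2E,5R,9R,13R)-5-hydroxy-N-methoxy-N,5,9,13,17-pentamethyloctadec-2-enamide | CON(C)C(=O)/C=C/C[C@](C)(O)CCC[C@H](C)CCC[C@H](C)CCCC(C)C | intermediate
7 | (5R,9R,13R)-5-hydroxy-N-methoxy-N,5,9,13,17-pentamethyloctadecanamide | CON(C)C(=O)CCC[C@](C)(O)CCC[C@H](C)CCC[C@H](C)CCCC(C)C | intermediate
8 | but-2-yne | CC#CC | starting material
9 | propanal | CCC=O | starting material
10 | (η2-but-2-yne)Ti(OiPr)2 (titanacyclopropene) | CC1=C(C)[Ti]1(OC(C)C)OC(C)C | intermediate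
11 | 5-ethyl-3,4-dimethyl-2,2-di(propan-2-yloxy)-1-oxa-2-titanacyclopent-3-ene | CCC1O[Ti](OC(C)C)(OC(C)C)C(C)=C1C | intermediate
12 | (Z)-5-iodo-4-methylhex-4-en-3-ol (racemic) | CCC(O)/C(C)=C(\I)C | intermediate
13 | dilithium derivative of 12 (lithium on oxygen and on the alkene carbon cis to the carbinol carbon) | CCC(O[Li])/C(C)=C(\[Li])C | intermediate
14 | (4Z,10R,14R,18R)-3,10-dihydroxy-4,5,10,14,18,22-hexamethyltricos-4-en-6-one (C3 epimers) | CCC(O)/C(C)=C(C)\C(=O)CCC[C@](C)(O)CCC[C@H](C)CCC[C@H](C)CCCC(C)C | intermediate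
15 | (4R,8R,12R)-1-(5-ethyl-3,4-dimethylfuran-2-yl)-4,8,12,16-tetramethylheptadecan-4-ol | CCc1oc(CCC[C@](C)(O)CCC[C@H](C)CCC[C@H](C)CCCC(C)C)c(C)c1C | intermediate
16 | (4Z,10R,14R,18R)-10-hydroxy-4,5,10,14,18,22-hexamethyltricos-4-ene-3,6-dione | CCC(=O)/C(C)=C(C)\C(=O)CCC[C@](C)(O)CCC[C@H](C)CCC[C@H](C)CCCC(C)C | intermediate
17 | (4Z,10R,14R,18R)-4,5,10,14,18,22-hexamethyl-3,6,10-tris(triethylsilyloxy)tricosa-2,4,6-triene (enol ether geometry undefined) | CC=C(O[Si](CC)(CC)CC)/C(C)=C(C)\C(O[Si](CC)(CC)CC)=CCC[C@](C)(O[Si](CC)(CC)CC)CCC[C@H](C)CCC[C@H](C)CCCC(C)C | intermediate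
18 | 2,3,5-trimethyl-6-[(3R,7R,11R)-3,7,11,15-tetramethyl-3-(triethylsilyloxy)hexadecyl]cyclohex-2-ene-1,4-dione (C5/C6 undefined) | CC1C(CC[C@](C)(O[Si](CC)(CC)CC)CCC[C@H](C)CCC[C@H](C)CCCC(C)C)C(=O)C(C)=C(C)C1=O | intermediate
19 | 2,3,5-trimethyl-6-[(3R,7R,11R)-3,7,11,15-tetramethyl-3-(triethylsilyloxy)hexadecyl]benzene-1,4-diol | Cc1c(C)c(O)c(CC[C@](C)(O[Si](CC)(CC)CC)CCC[C@H](C)CCC[C@H](C)CCCC(C)C)c(C)c1O | intermediate
20 | 2,3,5-trimethyl-6-[(3R,7R,11R)-3,7,11,15-tetramethyl-3-(triethylsilyloxy)hexadecyl]cyclohexa-2,5-diene-1,4-dione | CC1=C(C)C(=O)C(CC[C@](C)(O[Si](CC)(CC)CC)CCC[C@H](C)CCC[C@H](C)CCCC(C)C)=C(C)C1=O | intermediate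
21 | 2-[(3R,7R,11R)-3-hydroxy-3,7,11,15-tetramethylhexadecyl]-3,5,6-trimethylcyclohexa-2,5-diene-1,4-dione (α-tocopherylquinone) | CC1=C(C)C(=O)C(CC[C@](C)(O)CCC[C@H](C)CCC[C@H](C)CCCC(C)C)=C(C)C1=O | target

**Step count and risks**

Total steps: 9. Longest linear sequence: 8 steps (steps 1–4 and 6–9, from phytol 1); iodide 12 is made in one step (step 5) and joins in step 6.

Steps most likely to fail:

- **Step 9 (proposed method).** The enol ether radical cation may be captured by methanol before the ring closes (α-methoxylation), or the enol ethers may be solvolysed in the electrolyte before they are oxidised. The fallback sets out from 17 and uses closed-shell chemistry. Thermal disrotatory 6π-electrocyclisation of the (Z)-triene (toluene, 110 °C) should give 2,3,5-trimethyl-6-alkyl-1,4-bis(triethylsilyloxy)cyclohexa-1,3-diene F1. Dehydrogenation with DDQ (benzene, 23 °C) should give the hydroquinone bis(triethylsilyl) ether F2. Oxidative desilylation with ceric ammonium nitrate (NH4)2Ce(NO3)6 in MeCN/H2O then gives quinone 20, where the route is rejoined at the acid stage of step 9.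

- **Step 8.** The O-silylated carbonyl may be attacked by the neighbouring carbonyl oxygen (cyclisation of the cis-enedione onto itself), deprotonation may occur at the vinylic methyl groups to give linear dienol ethers, or the enedione may isomerise from Z to E. The fallback sets out from 16 and bypasses 17. Inverse addition to LiN(iPr)2 (3.4 equiv, THF, −78 °C) gives by kinetic α'-deprotonation the trilithium dienolate alkoxide F3. Oxidative intramolecular enolate coupling with CuCl2 (DMF, −78 → 0 °C) should give 2,3,5-trimethyl-6-[(3R,7R,11R)-3-hydroxy-3,7,11,15-tetramethylhexadecyl]cyclohex-2-ene-1,4-dione F4. This enolises to α-tocopherylhydroquinone F5, which is oxidised by air on work-up, so the route is rejoined at the target 21.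

- **Step 6.** The hindered, strongly basic alkenyllithium may deprotonate the amide α-position instead of adding, or the halogen–metal exchange may be incomplete. The fallback sets out from 7 and 12 and avoids a basic organometallic. Reduction of 7 with i-Bu2AlH (THF, −78 °C) gives (5R,9R,13R)-5-hydroxy-5,9,13,17-tetramethyloctadecanal F6, which reacts through its open form. Nozaki–Hiyama–Kishi coupling with 12 (CrCl2, NiCl2 cat., DMF/DMSO, 23 °C) tolerates free hydroxyls and should give (4Z,10R,14R,18R)-4,5,10,14,18,22-hexamethyltricos-4-ene-3,6,10-triol F7. Oxidation with pyridinium chlorochromate (CH2Cl2, 23 °C), which takes (Z)-2-ene-1,4-diols to furans by oxidation, hemiketalisation and dehydration, rejoins the route at furan 15.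

**Further compounds**

F1 | step 9 | 2,3,5-trimethyl-6-[(3R,7R,11R)-3,7,11,15-tetramethyl-3-(triethylsilyloxy)hexadecyl]-1,4-bis(triethylsilyloxy)cyclohexa-1,3-diene | CC1C(CC[C@](C)(O[Si](CC)(CC)CC)CCC[C@H](C)CCC[C@H](C)CCCC(C)C)C(O[Si](CC)(CC)CC)=C(C)C(C)=C1O[Si](CC)(CC)CC
F2 | step 9 | 2,3,5-trimethyl-6-[(3R,7R,11R)-3,7,11,15-tetramethyl-3-(triethylsilyloxy)hexadecyl]-1,4-bis(triethylsilyloxy)benzene | Cc1c(C)c(O[Si](CC)(CC)CC)c(CC[C@](C)(O[Si](CC)(CC)CC)CCC[C@H](C)CCC[C@H](C)CCCC(C)C)c(C)c1O[Si](CC)(CC)CC
F3 | step 8 | trilithium (4Z,10R,14R,18R)-4,5,10,14,18,22-hexamethyltricosa-2,4,6-triene-3,6,10-triolate | CC=C(O[Li])/C(C)=C(C)\C(O[Li])=CCC[C@](C)(O[Li])CCC[C@H](C)CCC[C@H](C)CCCC(C)C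
F4 | step 8 | 2,3,5-trimethyl-6-[(3R,7R,11R)-3-hydroxy-3,7,11,15-tetramethylhexadecyl]cyclohex-2-ene-1,4-dione | CC1C(CC[C@](C)(O)CCC[C@H](C)CCC[C@H](C)CCCC(C)C)C(=O)C(C)=C(C)C1=O
F5 | step 8 | 2-[(3R,7R,11R)-3-hydroxy-3,7,11,15-tetramethylhexadecyl]-3,5,6-trimethylbenzene-1,4-diol | Cc1c(C)c(O)c(CC[C@](C)(O)CCC[C@H](C)CCC[C@H](C)CCCC(C)C)c(C)c1O
F6 | step 6 | (5R,9R,13R)-5-hydroxy-5,9,13,17-tetramethyloctadecanal | O=CCCC[C@](C)(O)CCC[C@H](C)CCC[C@H](C)CCCC(C)C
F7 | step 6 | (4Z,10R,14R,18R)-4,5,10,14,18,22-hexamethyltricos-4-ene-3,6,10-triol | CCC(O)/C(C)=C(C)\C(O)CCC[C@](C)(O)CCC[C@H](C)CCC[C@H](C)CCCC(C)C
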